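**Plan**
- Cuts: first the two O–Si bonds, then the C4 ketone back to a C4 methyl ether. Ring C is cut at O1–C2 and C3–C4. On ring B the cuts are the C3'–CH2 (prenyl) bond and the vinyl C=C bond.
- Enabling feature: O1–C8a–C4a–C4 is a 1-oxadiene on the edge of ring A, that is, an ortho-quinone methide already oxygenated at C4. C2=C3 bearing ring B is a para-alkoxystyrene, so ring C is the [4+2] adduct of the two.
- Forward order: rings A and B are purchased. The ring A aldehyde is bis-silylated, and the ring B aldehyde is methylenated and then prenylated. Ring C, the only ring built, closes in one three-component reaction of aldehyde, methanol and styrene.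
- Stereochemistry: C2 (S) comes from the chiral anion of a confined Brønsted acid in the cycloaddition. C4 is set alongside it (2,4-cis) and is deleted on oxidation.
- End game: C4–OMe to C4–OH, oxidation, then acidic fluoride. The configurationally fragile flavanone exists only in the last two steps.

Key step: step 4

Assumption: the sense of induction of the confined acid cannot be derived from precedent; its two enantiomers are equally accessible, and the one used is chosen so that 2S is formed.

Step 1
Reactants: 1 2,4,6-trihydroxybenzaldehyde
Product: 2 2-hydroxy-4,6-bis(tert-butyldimethylsilyloxy)benzaldehyde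
Conditions: TBSCl (2.1 equiv), imidazole, DMF, 0 °C to rt
Reagents that add atoms: tert-butyldimethylsilyl chloride, CC(C)(C)[Si](C)(C)Cl
Why: Silyl ether formation, in which the acidic 4-OH and one of the two equivalent ortho phenols react first and the last phenol, locked in a hydrogen bond to the formyl oxygen, is left free with two equivalents of chloride, as is routine for acylphloroglucinols.

Step 2
Reactants: 3 3-bromo-4-methoxybenzaldehyde
Product: 4 2-bromo-1-methoxy-4-vinylbenzene (3-bromo-4-methoxystyrene)
Conditions: MePPh3Br, KOt-Bu, THF, 0 °C to rt
Reagents that add atoms: methyltriphenylphosphonium bromide, C[P+](c1ccccc1)(c1ccccc1)c1ccccc1.[Br-]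
Why: Wittig methylenation of a non-enolisable aromatic aldehyde, to which the aryl bromide and the methyl ether are inert.

Step 3
Reactants: 4 2-bromo-1-methoxy-4-vinylbenzene; 5 3-methylbut-2-enylboronic acid pinacol ester (prenyl-Bpin)
Product: 6 1-methoxy-2-(3-methylbut-2-enyl)-4-vinylbenzene (4-methoxy-3-prenylstyrene)
Conditions: PdCl2(IPent)(3-chloropyridine) (2 mol%), 5 M aq KOH, THF, 70 °C (IPent = 1,3-bis[2,6-di(pentan-3-yl)phenyl]imidazol-2-ylidene)
Reagents that add atoms: none
Why: Suzuki–Miyaura allyl–aryl coupling, placed after the methylenation because an allylboronate would add to a free aldehyde; the very bulky carbene ligand steers prenylboronates to the linear product through reductive elimination from the primary σ-allylpalladium species, and fast transmetalation under aqueous hydroxide should outrun Heck reaction at the vinyl group.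

Step 4
Reactants: 2 2-hydroxy-4,6-bis(tert-butyldimethylsilyloxy)benzaldehyde; 6 4-methoxy-3-prenylstyrene (1.5 equiv); 7 methanol (1.5 equiv)
Product: 9 (2S,4S)-5,7-bis(tert-butyldimethylsilyloxy)-4,4'-dimethoxy-3'-(3-methylbut-2-enyl)flavan (2,4-cis), via methoxy ortho-quinone methide 8 (not isolated)
Conditions: imidodiphosphoric acid built from two homochiral 3,3'-bis(2,4,6-triethylphenyl)-BINOL units (5 mol%, enantiomer that gives 2S), 3 Å MS, toluene, −20 °C; chromatography to the single cis diastereomer
Reagents that add atoms: none
Why: Proposed new method: the acid condenses 2 with methanol (hemiacetal, then loss of water to the sieves, which exclude methanol) to an aryl oxocarbenium ion that is the O-protonated form of 8 and stays hydrogen-bonded and ion-paired inside the chiral imidodiphosphate. The unsubstituted CH2 terminus of 6 attacks the electrophilic carbon (future C4) while the ring A oxygen closes onto the developing 4-methoxybenzylic centre (future C2), so C3–C4 and O1–C2 form in one concerted but asynchronous inverse-electron-demand oxa-[4+2] event that restores the aromaticity of ring A. The closest known reaction types are the confined-acid-catalysed intramolecular [4+2] cycloaddition of ortho-quinone methides generated from salicylaldehydes and unsaturated alcohols, and the racemic acid-catalysed chroman synthesis from salicylaldehyde, orthoformate and styrene; new here is the intermolecular enantioselective merger of the two. Ring C closes by intermolecular [4+2] cycloaddition, four atoms (O1, C8a, C4a, C4) coming from 8 and two (C3, C2) from 6, with regiochemistry fixed by the matched polarity of the partners. The anion pocket leaves one face of the bound heterodiene open and so sets C4, and it sets C2 through the endo placement of ring B (2,4-cis); because an exo adduct formed on the same face would carry 2R, 9 is freed from any trans isomer before C4 is erased. The step needs the vinyl group to react ahead of the prenyl alkene and ahead of acid-induced oligomerisation: the para-methoxy group makes the vinyl CH2 the most nucleophilic and least hindered alkene carbon present, and the moderate acidity of the catalyst, the low temperature and near-stoichiometric methanol should spare the trisubstituted alkene, the aryl silyl ethers and the C4 ether of 9.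

Step 5
Reactants: 9 (2S,4S)-5,7-bis(tert-butyldimethylsilyloxy)-4,4'-dimethoxy-3'-prenylflavan
Product: 10 (2S)-5,7-bis(tert-butyldimethylsilyloxy)-4'-methoxy-3'-prenylflavan-4-ol (mixture of C4 epimers, used as such)
Conditions: TsOH·H2O (10 mol%), THF/H2O 4:1, rt
Reagents that add atoms: water, O
Why: SN1 solvolysis of a benzylic ether, since the C4 cation is stabilised by O1 and the 5- and 7-oxygens and therefore ionises under acid too dilute to touch the aryl silyl ethers, the prenyl group or the far less basic O1–C2 bond, and the large excess of water drives the exchange.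

Step 6
Reactants: 10 (2S)-5,7-bis(tert-butyldimethylsilyloxy)-4'-methoxy-3'-prenylflavan-4-ol
Product: 11 (2S)-5,7-bis(tert-butyldimethylsilyloxy)-4'-methoxy-3'-prenylflavanone
Conditions: Dess–Martin periodinane, pyridine, CH2Cl2, 0 °C to rt
Reagents that add atoms: none
Why: Dess–Martin oxidation of a secondary benzylic alcohol, in which both C4 epimers converge on one ketone and the pyridine buffer keeps the medium too mild for ionisation at C4 or for ring opening of the new flavanone, so C2 is untouched.

Step 7
Reactants: 11 (2S)-5,7-bis(tert-butyldimethylsilyloxy)-4'-methoxy-3'-prenylflavanone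
Product: 12 4'-O-methyllicoflavanone, (2S)-5,7-dihydroxy-4'-methoxy-3'-(3-methylbut-2-enyl)flavanone
Conditions: Et3N·3HF, THF, 0 °C to rt
Reagents that add atoms: none
Why: Fluoride cleavage of aryl silyl ethers, made easy because both silyloxy groups are conjugated with the ketone; the slightly acidic amine–HF reagent releases phenols rather than phenoxides, so the retro-oxa-Michael opening to the chalcone that racemises flavanones is not triggered.

**Compound list**
1 | 2,4,6-trihydroxybenzaldehyde | O=Cc1c(O)cc(O)cc1O | starting material
2 | 2-hydroxy-4,6-bis(tert-butyldimethylsilyloxy)benzaldehyde | O=Cc1c(O)cc(O[Si](C)(C)C(C)(C)C)cc1O[Si](C)(C)C(C)(C)C | intermediate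
3 | 3-bromo-4-methoxybenzaldehyde | COc1ccc(C=O)cc1Br | starting material
4 | 2-bromo-1-methoxy-4-vinylbenzene | C=Cc1ccc(OC)c(Br)c1 | intermediate
5 | 3-methylbut-2-enylboronic acid pinacol ester | CC(C)=CCB1OC(C)(C)C(C)(C)O1 | starting material
6 | 1-methoxy-2-(3-methylbut-2-enyl)-4-vinylbenzene | C=Cc1ccc(OC)c(CC=C(C)C)c1 | intermediate
7 | methanol | CO | starting material
8 | 6-(methoxymethylidene)-3,5-bis(tert-butyldimethylsilyloxy)cyclohexa-2,4-dien-1-one (alkene geometry not fixed, in equilibrium with its O-protonated oxocarbenium form) | COC=C1C(=O)C=C(O[Si](C)(C)C(C)(C)C)C=C1O[Si](C)(C)C(C)(C)C | intermediate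
9 | (2S,4S)-5,7-bis(tert-butyldimethylsilyloxy)-4,4'-dimethoxy-3'-(3-methylbut-2-enyl)flavan | COc1ccc([C@@H]2C[C@H](OC)c3c(O[Si](C)(C)C(C)(C)C)cc(O[Si](C)(C)C(C)(C)C)cc3O2)cc1CC=C(C)C | intermediate
10 | (2S)-5,7-bis(tert-butyldimethylsilyloxy)-4'-methoxy-3'-(3-methylbut-2-enyl)flavan-4-ol, C4 epimers | COc1ccc([C@@H]2CC(O)c3c(O[Si](C)(C)C(C)(C)C)cc(O[Si](C)(C)C(C)(C)C)cc3O2)cc1CC=C(C)C | intermediate
11 | (2S)-5,7-bis(tert-butyldimethylsilyloxy)-4'-methoxy-3'-(3-methylbut-2-enyl)flavanone | COc1ccc([C@@H]2CC(=O)c3c(O[Si](C)(C)C(C)(C)C)cc(O[Si](C)(C)C(C)(C)C)cc3O2)cc1CC=C(C)C | intermediate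
12 | 4'-O-methyllicoflavanone | COc1ccc([C@@H]2CC(=O)c3c(O)cc(O)cc3O2)cc1CC=C(C)C | target

**Step count**
Total steps: 7. Longest linear sequence: 6 (3 → 4 → 6 → 9 → 10 → 11 → 12).

**Steps most likely to fail**

Step 4 (labelled step).
- What may go wrong:
  - poor facial selectivity, or leakage into the exo mode;
  - slow turnover because the bulky 6-silyloxy group fits the confined pocket badly;
  - cationic oligomerisation of the styrene, or methanol addition to it;
  - re-ionisation of the product at C4 followed by a second alkylation.
- Fallback, known chemistry only, from 2 and 6 back to 11: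
  - The established racemic three-component reaction (trimethyl orthoformate, catalytic Sc(OTf)3, CH2Cl2, 0 °C) should give racemic 2,4-cis-5,7-bis(tert-butyldimethylsilyloxy)-4,4'-dimethoxy-3'-prenylflavan F1.
  - The conditions of steps 5 and 6 then lead through racemic 5,7-bis(tert-butyldimethylsilyloxy)-4'-methoxy-3'-prenylflavan-4-ol F2 to racemic 5,7-bis(tert-butyldimethylsilyloxy)-4'-methoxy-3'-prenylflavanone F3.
  - Kinetic resolution follows by Noyori asymmetric transfer hydrogenation (RuCl(p-cymene)[(R,R)-TsDPEN], HCO2H/Et3N). It should reduce the 2R enantiomer to (2R,4R)-5,7-bis(tert-butyldimethylsilyloxy)-4'-methoxy-3'-prenylflavan-4-ol F4 and leave the 2S ketone.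
  - The 2S ketone, separated by chromatography, is 11.

Step 5.
- What may go wrong:
  - diversion of the C4 cation into elimination to the flav-3-ene, or Friedel–Crafts self-condensation with another ring A;
  - acid-induced ionisation of O1–C2, which would erode the configuration at C2;
  - partial loss of silyl groups.
- Fallback, from 9 directly to 11:
  - Oxidative cleavage of the benzylic methyl ether with DDQ in CH2Cl2/pH 7 buffer at 0 °C proceeds by hydride abstraction at C4 and capture of the oxocarbenium ion by water.
  - The hemiketal then collapses to the ketone. This avoids Brønsted acid and bypasses 10.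
  - No compound outside the list arises on this path (entry F0).

Step 3.
- What may go wrong:
  - allyl transfer at the substituted terminus, giving the reverse-prenyl isomer;
  - Heck oligomerisation through the vinyl group;
  - protodeboronation of the allylboronate.
- Fallback, from 3 back to 6:
  - The metal and the order of events are changed. Stille coupling of 3 with tributyl(3-methylbut-2-enyl)stannane (Pd(PPh3)4, LiCl, DMF, 90 °C) uses a reagent that does not add to aldehydes without a Lewis acid.
  - It should give 4-methoxy-3-(3-methylbut-2-enyl)benzaldehyde F5.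
  - Wittig methylenation under the conditions of step 2 then delivers 6.

**Further compounds**
F1 | step 4 | racemic 2,4-cis-5,7-bis(tert-butyldimethylsilyloxy)-4,4'-dimethoxy-3'-(3-methylbut-2-enyl)flavan | COc1ccc(C2CC(OC)c3c(O[Si](C)(C)C(C)(C)C)cc(O[Si](C)(C)C(C)(C)C)cc3O2)cc1CC=C(C)C
F2 | step 4 | racemic 5,7-bis(tert-butyldimethylsilyloxy)-4'-methoxy-3'-(3-methylbut-2-enyl)flavan-4-ol | COc1ccc(C2CC(O)c3c(O[Si](C)(C)C(C)(C)C)cc(O[Si](C)(C)C(C)(C)C)cc3O2)cc1CC=C(C)C
F3 | step 4 | racemic 5,7-bis(tert-butyldimethylsilyloxy)-4'-methoxy-3'-(3-methylbut-2-enyl)flavanone | COc1ccc(C2CC(=O)c3c(O[Si](C)(C)C(C)(C)C)cc(O[Si](C)(C)C(C)(C)C)cc3O2)cc1CC=C(C)C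
F4 | step 4 | (2R,4R)-5,7-bis(tert-butyldimethylsilyloxy)-4'-methoxy-3'-(3-methylbut-2-enyl)flavan-4-ol | COc1ccc([C@H]2C[C@@H](O)c3c(O[Si](C)(C)C(C)(C)C)cc(O[Si](C)(C)C(C)(C)C)cc3O2)cc1CC=C(C)C
F0 | step 5 | none | none
F5 | step 3 | 4-methoxy-3-(3-methylbut-2-enyl)benzaldehyde | COc1ccc(C=O)cc1CC=C(C)C
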